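## Structural features

Alopecurone G is a (2S)-flavanone: benzo ring A (C4a to C8a) is fused to the dihydropyranone ring C (O1, C2, C3, C4), and the 2-methoxy-4-hydroxyphenyl ring B sits on C2. Ring A carries a 7-hydroxyl and, between C7–OH and the ring oxygen on C8a, an 8-lavandulyl chain whose one stereocentre (R, bearing isopropenyl and prenyl) is one methylene away from C8. The two stereocentres (C2 and the lavandulyl carbon) are linked only through O1–C8a–C8–CH2, so neither can steer the other and each must be set independently. Fragile points are:

- C2, a benzylic ether beta to the C4 ketone. Base opens it by retro-oxa-Michael reaction (more easily if the 4'-oxygen is a phenoxide), and acid can ionise it because ring B carries two donor oxygens.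
- The two alkenes of the lavandulyl group. Acid would cyclise the isopropenyl unit onto the 7-hydroxyl; strong electrophiles and hydrogenation are excluded.

The real difficulty is the contiguous C7(OH)–C8(alkyl)–C8a(O) pattern. C-alkylation of a preformed resorcinol ring is not regioselective, and a beta-branched lavandulyl electrophile prefers elimination. The key step uses the fact that C7 can start as an ester carbonyl and that C8 is gamma to the C4 carbonyl through the C8a=C4a enol-ether bond of a monocyclic 2-aryl-2,3-dihydropyran-4-one. A Z-acrylate on C4a holds C7 next to C8, so forming C7–C8 closes ring A last and places the lavandulyl group between the two oxygens by construction.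

## Logic of the disconnections

**19 to 18.** The O–Si bond at the 4'-oxygen is cut. This oxygen must stay masked through every basic step, because a phenoxide para to C2 would labilise C2–O1. A triisopropylsilyl ether is used instead of a tert-butyldimethylsilyl ether, since it has to survive amidine base and methanol. The skeleton is unchanged. The forward step must be neither basic nor acidic, hence buffered fluoride.

**18 to 16.** The C7–C8 bond of ring A is cut, turning C7 into a methyl ester carbon and C8 into a CH2 gamma to the C4 carbonyl. A trisubstituted benzene with three contiguous substituents becomes a side chain and an acrylate on a monocyclic pyranone that already holds both stereocentres. The forward step must remove a C8 proton and not a C3 proton, needs Z geometry at C5=C6, and must not expose the silyl ether or C2 to strong base.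

**16 to 13 and 15.** The sp2–sp2 bond between C4a and C5 is cut. The Z-alkene arrives preformed in 15, so its geometry is not made on the hindered ring. The coupling must retain alkene geometry and run without base, so that 16 neither isomerises nor cyclises early.

**13 to 12.** The C–I bond at the enol-ether alpha carbon is cut. This leaves the simplest ring C carrier of both stereocentres. The iodination must pick this carbon over two isolated alkenes and an electron-rich arene.

**12 to 8 and 10.** C2–C3 and O1–C8a are cut, a hetero-Diels–Alder disconnection. Ring C and the C2 configuration arise in one catalytic operation from an achiral aldehyde. The diene must be a single regioisomer. A bis-silyl dienol ether of an unsymmetrical 1,3-diketone would not be, because its methyl and methylene flanks are not differentiated and a silyl group shuttles between the two oxygens of a beta-silyloxy enone. In 8 the two oxygens are different (methoxy on the future C8a, silyloxy on the future C4), which fixes the nucleophilic terminus. The forward step needs Si-face attack on a deactivated, ortho-substituted aldehyde.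

**8 to 7 to 6.** The O–Si bond and then the C–OMe bond are cut, leading back to an ynone. In 6 the future C8a is an alkyne carbon attached to the side chain, so methanol can only add there, and only the methyl ketone flank of 7 can be enolised kinetically. The forward steps need conjugate addition without alkyne isomerisation and alpha'-deprotonation in preference to gamma-deprotonation.

**6 to 3.** The acetyl–alkyne bond is cut and the alkyne is traced to a methyl ketone, whose carbonyl carbon becomes C8a and whose methyl becomes C4a. The forward step needs kinetic enolisation at the methyl group, complete elimination to the acetylide, and acylation without over-addition.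

**3 to 2 to 1.** The trisubstituted C=C of the prenyl group is cut (olefination of an aldehyde), and the two carbonyl carbons of 2 are rejoined as the ring alkene of 1. The stereocentre with isopropenyl and two different CH2 arms is already present in 1. This replaces an auxiliary-controlled alkylation and an SN2 reaction at a beta-branched homoallylic halide (which favours E2) with two steps from the chiral pool. The forward steps need ozone to select the trisubstituted ring alkene and the ylide to select the aldehyde over the ketone.

**10 to 9 and 15 to 14.** An O–Si bond and a C–Sn bond are cut. Both lead to commercial materials. The hydrostannation must give the Z isomer.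

## Other disconnections considered

**Alternative 1:** Ring A is cut at C8–C8a, C6–C7 and C4a–C8a. Irradiation of diazoketone A2 with lavandulyl siloxyalkyne A3 would start a cascade of Wolff rearrangement, [2+2] cycloaddition, four-electron ring opening and six-electron ring closure, ending in phenol A1.

- In favour: the lavandulyl group lands between the two oxygens without ambiguity. The two oxygens emerge differentiated (free at C8a, silylated at C7). The medium is neutral and the cascade type is well established.
- Against: A1 contains neither ring C nor C2. The masked C4 carbon must be unveiled, raised to the ketone level and joined to ring B, and C2 must then be set in a late ring closure at an electron-rich benzylic carbon, which is where C2 is most at risk. A3 needs the lavandulyl unit homologated and converted into a sensitive ynol ether. The diazo compound and the photochemistry limit scale, and the side-chain alkenes are exposed to a ketene under irradiation.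
- Comparison: on mechanistic precedent this alternative is the better one, and on regiocontrol at ring A the two are equal. The chosen plan sets C2 early on a simple aldehyde and never forms the C2–O bond at a late stage. It should also be shorter, because the steps after A1 plus the two fragment syntheses exceed the ten-step longest sequence proposed here.

**Alternative 2:** Ring C is cut at O1–C8a. Triflate A5, which carries the S carbinol, would be closed by intramolecular palladium-catalysed aryl ether formation to give flavanol silyl ether A4. Configuration is retained because the C2–O bond is not touched.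

- In favour: C2 is made in an open chain by mature carbonyl chemistry. During ring closure C4 is not a ketone, so there is no retro-oxa-Michael channel. On the configurational security of C2 in the ring-forming event this alternative is better than the chosen plan, and its reaction type is precedented.
- Against: the triflate is flanked on both sides (lavandulyl at C8, the side chain at C4a), which hinders oxidative addition and reductive elimination. Beta-hydride elimination of the secondary palladium alkoxide competes. The regiochemical problem of ring A is not solved but moved into the preparation of a fully substituted arene. After A4, desilylation, oxidation at C4 and acidic removal of two methoxymethyl groups are needed, and acid endangers both the isopropenyl/7-hydroxyl pair and C2. A mixture of C4 epimers is carried along.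
- Comparison: structurally it keeps a classical arene-first order and pays for it in protecting-group and redox steps. The chosen plan avoids C4 redox changes and acidic deprotection and should be several steps shorter.

**Alternative 3:** Ring A is cut at C5–C6 and C4a–C8a. Diels–Alder addition of ketene acetal diene A7 to terminal ynone A8, followed by loss of the methoxy group, would give the chelated hydroxy ketone A6. Desilylation and ring closure with inversion (hence the R carbinol) would follow.

- In favour: two chains of similar size, each with one stereocentre, are joined as ring A forms. Regiochemistry follows from the polarity of the partners, and the C8a hydroxyl appears free. On convergence this alternative is better than the chosen linear plan, and the benzannulation type is known.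
- Against: A7 is a fully substituted, hydrolytically labile diene with the bulky lavandulyl group on an inner carbon, and its preparation again needs an SN2 reaction at the beta-branched lavandulyl carbon. A8 is prone to beta-elimination. The closure after A6 is an inversion at a benzylic carbinol with two donor oxygens and a hindered, hydrogen-bonded phenol, where ionisation (loss of C2 purity) and elimination compete. Three silyl groups must then be removed.
- Comparison: the longest sequences are comparable (equal on this point). The chosen plan takes on an unprecedented bond formation but keeps C2 inside an intact ring from the moment it is made.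

Key step: step 11

Remarks on the chemistry:

- The 4'-oxygen is carried as a triisopropylsilyl ether in 16 and 18. Their carbon skeletons and configurations are otherwise as drawn, and no error was found in them.
- The CIP descriptor of the side-chain centre changes from S (1 to 16) to R (17 to 19) without any change in space, because the neighbouring carbon becomes aromatic.
- Assumption: the titanium complex of (S)-BINOL directs the diene to the Si face of 10, as this catalyst family does with other aryl aldehydes. If the ortho-methoxy group reverses the sense, (R)-BINOL is used and nothing else changes.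
- Assumption: commercial (S)-(−)-limonene of high enantiomeric purity is used, and its purity becomes that of the side-chain centre.

## Route

Step 1
Reactants: 1 (S)-(−)-limonene
Product: 2 (3S)-6-oxo-3-(prop-1-en-2-yl)heptanal
Conditions: O3 (1.0 equiv), CH2Cl2–MeOH, −78 °C; then Me2S, −78 °C → rt
Reagents that add atoms: ozone, [O-][O+]=O
Why: Ozonolysis; ozone attacks the electron-rich trisubstituted ring alkene much faster than the 1,1-disubstituted isopropenyl group, so one equivalent at low temperature should cleave only the ring. The stereocentre is not alpha to either new carbonyl and is untouched.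

Step 2
Reactants: 2 (3S)-6-oxo-3-(prop-1-en-2-yl)heptanal
Product: 3 (5S)-8-methyl-5-(prop-1-en-2-yl)non-7-en-2-one
Conditions: i-PrPPh3I, n-BuLi, THF, 0 °C; then 2, −78 → 0 °C
Reagents that add atoms: isopropyltriphenylphosphonium iodide, CC(C)[P+](c1ccccc1)(c1ccccc1)c1ccccc1.[I-]
Why: Wittig olefination; the hindered non-stabilised ylide should add to the aldehyde far faster than to the methyl ketone at low temperature, completing the prenyl terminus. The stereocentre is beta to the reacting carbonyl and cannot epimerise.

Step 3
Reactants: 3 (5S)-8-methyl-5-(prop-1-en-2-yl)non-7-en-2-one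
Product: 6 (7S)-10-methyl-7-(prop-1-en-2-yl)undec-9-en-3-yn-2-one, via enol diethyl phosphate 4 (not isolated), via lithium acetylide 5 (not isolated)
Conditions: LiN(iPr)2 (1.1 equiv), THF, −78 °C; ClP(O)(OEt)2, −78 °C → rt; LiN(iPr)2 (2.3 equiv), −78 °C → rt; MeC(O)N(OMe)Me (1.5 equiv), −78 → 0 °C; aq. NH4Cl
Reagents that add atoms: N-methoxy-N-methylacetamide, CC(=O)N(C)OC
Why: Kinetic enolisation at the methyl group and O-phosphorylation, then elimination with excess amide base, is the established conversion of a methyl ketone into a terminal acetylide. The acetylide is acylated in the same flask by the N-methoxy-N-methyl amide, whose chelated adduct prevents over-addition. The former carbonyl carbon becomes the alkyne carbon destined to be C8a.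

Step 4
Reactants: 6 (7S)-10-methyl-7-(prop-1-en-2-yl)undec-9-en-3-yn-2-one
Product: 7 (3E,7S)-4-methoxy-10-methyl-7-(prop-1-en-2-yl)undeca-3,9-dien-2-one (E/Z mixture acceptable)
Conditions: MeOH (5 equiv), PBu3 (10 mol %), CH2Cl2, 0 °C → rt
Reagents that add atoms: methanol, CO
Why: Phosphine-catalysed conjugate addition of an alcohol to an ynone; the methoxy group can only end on the carbon that bears the side chain, so the enol-ether flank and the methyl ketone flank are fixed. The alkene geometry is erased in step 7.

Step 5
Reactants: 7 (3E,7S)-4-methoxy-10-methyl-7-(prop-1-en-2-yl)undeca-3,9-dien-2-one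
Product: 8 {[(3E,7S)-4-methoxy-10-methyl-7-(prop-1-en-2-yl)undeca-1,3,9-trien-2-yl]oxy}(trimethyl)silane, used crude
Conditions: LiN(iPr)2, THF, −78 °C; TMSCl, −78 → 0 °C; pentane, filtration
Reagents that add atoms: chlorotrimethylsilane, C[Si](C)(C)Cl
Why: Kinetic deprotonation of a beta-alkoxy enone by a lithium amide occurs at the alpha' methyl and not at the gamma methylene. O-Silylation then gives the 1-methoxy-3-silyloxy diene as one regioisomer.

Step 6
Reactants: 9 4-hydroxy-2-methoxybenzaldehyde
Product: 10 2-methoxy-4-(triisopropylsilyloxy)benzaldehyde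
Conditions: TIPSCl, imidazole, DMF, rt
Reagents that add atoms: chlorotriisopropylsilane, CC(C)[Si](Cl)(C(C)C)C(C)C
Why: Standard phenol silylation; the bulky aryl silyl ether should tolerate the Lewis acid of step 7 and the amidine base with methanol of step 11, and is still cleaved by fluoride.

Step 7
Reactants: 8 {[(3E,7S)-4-methoxy-10-methyl-7-(prop-1-en-2-yl)undeca-1,3,9-trien-2-yl]oxy}(trimethyl)silane; 10 2-methoxy-4-(triisopropylsilyloxy)benzaldehyde
Product: 12 (2S)-2-[2-methoxy-4-(triisopropylsilyloxy)phenyl]-6-[(3S)-6-methyl-3-(prop-1-en-2-yl)hept-5-en-1-yl]-2,3-dihydro-4H-pyran-4-one, via silylated aldol adduct 11 (not isolated)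
Conditions: Ti(OiPr)4 (20 mol %), (S)-BINOL (22 mol %), 4 Å MS, toluene, 0 °C → rt; then TFA (cat.), CH2Cl2, 0 °C
Reagents that add atoms: none
Why: Catalytic enantioselective hetero-Diels–Alder reaction of an aldehyde with a 1-alkoxy-3-silyloxy diene, which runs through a Mukaiyama aldol adduct that cyclises with loss of the methoxy group on brief acid treatment. The tetravalent titanium BINOLate binds the aldehyde and shields one face, so the diene terminus adds to the Si face and sets C2 as S. The side-chain stereocentre is remote and has no influence.

Step 8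
Reactants: 12 (2S)-2-[2-methoxy-4-(triisopropylsilyloxy)phenyl]-6-[(3S)-6-methyl-3-(prop-1-en-2-yl)hept-5-en-1-yl]-2,3-dihydro-4H-pyran-4-one
Product: 13 (2S)-5-iodo-2-[2-methoxy-4-(triisopropylsilyloxy)phenyl]-6-[(3S)-6-methyl-3-(prop-1-en-2-yl)hept-5-en-1-yl]-2,3-dihydro-4H-pyran-4-one
Conditions: I2, pyridine, CH2Cl2, 0 °C → rt, dark
Reagents that add atoms: iodine, [I][I]
Why: Alpha-iodination of a beta-alkoxy enone; C5 is the nucleophilic enol-ether carbon, and pyridine removes the proton. Iodine buffered by pyridine does not add irreversibly to isolated alkenes and should not substitute an aryl ether.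

Step 9
Reactants: 14 methyl propiolate
Product: 15 methyl (2Z)-3-(tributylstannyl)prop-2-enoate
Conditions: Bu3SnH (1.0 equiv), Et3B (10 mol %), air (trace), toluene, −78 → 0 °C; chromatography
Reagents that add atoms: tributyltin hydride, CCCC[SnH](CCCC)CCCC
Why: Radical hydrostannation; the stannyl radical adds to the terminal carbon, and hydrogen transfer to the vinyl radical anti to tin gives the Z-stannyl acrylate as the kinetic product at low temperature. E and alpha isomers are removed by chromatography.

Step 10
Reactants: 13 (2S)-5-iodo-2-[2-methoxy-4-(triisopropylsilyloxy)phenyl]-6-[(3S)-6-methyl-3-(prop-1-en-2-yl)hept-5-en-1-yl]-2,3-dihydro-4H-pyran-4-one; 15 methyl (2Z)-3-(tributylstannyl)prop-2-enoate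
Product: 16 methyl (2Z)-3-{(2S)-2-[2-methoxy-4-(triisopropylsilyloxy)phenyl]-6-[(3S)-6-methyl-3-(prop-1-en-2-yl)hept-5-en-1-yl]-4-oxo-3,4-dihydro-2H-pyran-5-yl}prop-2-enoate
Conditions: Pd2(dba)3 (5 mol %), AsPh3 (20 mol %), CuI (20 mol %), DMF, rt → 40 °C, dark
Reagents that add atoms: none
Why: Stille coupling; zerovalent palladium inserts into the C5–I bond of the alpha-iodoenone, and copper-assisted transfer of the alkenyl group proceeds with retention of Z geometry. The base-free medium leaves the acidic C8–H of the product alone.

Step 11
Reactants: 16 methyl (2Z)-3-{(2S)-2-[2-methoxy-4-(triisopropylsilyloxy)phenyl]-6-[(3S)-6-methyl-3-(prop-1-en-2-yl)hept-5-en-1-yl]-4-oxo-3,4-dihydro-2H-pyran-5-yl}prop-2-enoate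
Product: 18 (2S)-7-hydroxy-2-[2-methoxy-4-(triisopropylsilyloxy)phenyl]-8-[(2R)-5-methyl-2-(prop-1-en-2-yl)hex-4-en-1-yl]-2,3-dihydro-4H-chromen-4-one, via cyclohexadienone tautomer 17 (not isolated)
Conditions: DBU (2 equiv), MeOH (5 equiv), MeCN, 0 °C → rt; then AcOH, 0 °C
Reagents that add atoms: none
Why: Proposed new method: DBU reversibly removes a C8 proton, the only C–H whose anion is delocalised through C8a=C4a into both the C4 ketone and the acrylate ester; this carbanion adds to the ester carbon C7 held in reach by the Z C5=C6 bond (6-exo-trig closure of ring A), methoxide leaves to give cyclohexadienone 17, and 17 enolises irreversibly to the 7-phenoxide. The closest known reaction types are the vinylogous Dieckmann condensation of gamma-deprotonated enones and the base-mediated Claisen cyclisation and aromatisation of poly-beta-carbonyl chains to resorcinols; new here is a dihydropyranone enol ether as the relay combined with an acrylate as the acyl acceptor. No stereocentre is created: C8 of 17 is transient and becomes sp2, C2 is not involved, and the side-chain centre lies two carbons from C8. The selectivity needed is deprotonation at C8 and not at C3, and it should be secured by the far higher acidity of the doubly vinylogous C8–H towards a weak amidine base, which keeps the C3 enolate (whose beta-elimination of O1 would open ring C and racemise C2) at a negligible level. O-Acylation by the dienolate oxygen and E/Z isomerisation of the acrylate are reversible under DBU and methanol, whereas C-acylation ends in the arene and drains these equilibria. The product phenoxide is a vinylogous carboxylate that lowers the acidity of C3–H, and a prompt acetic acid quench returns the neutral flavanone before ring C can open. The triisopropylsilyl ether keeps the 4'-oxygen from becoming a phenoxide para to C2.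

Step 12
Reactants: 18 (2S)-7-hydroxy-2-[2-methoxy-4-(triisopropylsilyloxy)phenyl]-8-[(2R)-5-methyl-2-(prop-1-en-2-yl)hex-4-en-1-yl]-2,3-dihydro-4H-chromen-4-one
Product: 19 alopecurone G
Conditions: Bu4NF, AcOH (1:1.2), THF, 0 °C
Reagents that add atoms: none
Why: Fluoride-mediated cleavage of an aryl silyl ether; acetic acid keeps both phenols protonated, so C2 is never exposed to base, and the alkenes and the ketone are inert.

## Compound list

1 | (S)-(−)-limonene, (4S)-1-methyl-4-(prop-1-en-2-yl)cyclohex-1-ene | C=C(C)[C@@H]1CC=C(C)CC1 | starting material
2 | (3S)-6-oxo-3-(prop-1-en-2-yl)heptanal | C=C(C)[C@H](CC=O)CCC(C)=O | intermediate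
3 | (5S)-8-methyl-5-(prop-1-en-2-yl)non-7-en-2-one | C=C(C)[C@H](CC=C(C)C)CCC(C)=O | intermediate
4 | diethyl (5S)-8-methyl-5-(prop-1-en-2-yl)nona-1,7-dien-2-yl phosphate (formed in the flask) | C=C(C)[C@H](CC=C(C)C)CCC(=C)OP(=O)(OCC)OCC | intermediate
5 | lithium (5S)-8-methyl-5-(prop-1-en-2-yl)non-7-en-1-yn-1-ide (formed in the flask) | C=C(C)[C@H](CC=C(C)C)CCC#C[Li] | intermediate
6 | (7S)-10-methyl-7-(prop-1-en-2-yl)undec-9-en-3-yn-2-one | C=C(C)[C@H](CC=C(C)C)CCC#CC(C)=O | intermediate
7 | (3E,7S)-4-methoxy-10-methyl-7-(prop-1-en-2-yl)undeca-3,9-dien-2-one | C=C(C)[C@H](CC=C(C)C)CC/C(OC)=C\C(C)=O | intermediate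
8 | {[(3E,7S)-4-methoxy-10-methyl-7-(prop-1-en-2-yl)undeca-1,3,9-trien-2-yl]oxy}(trimethyl)silane | C=C(C)[C@H](CC=C(C)C)CC/C(OC)=C\C(=C)O[Si](C)(C)C | intermediate
9 | 4-hydroxy-2-methoxybenzaldehyde | COc1cc(O)ccc1C=O | starting material
10 | 2-methoxy-4-(triisopropylsilyloxy)benzaldehyde | COc1cc(O[Si](C(C)C)(C(C)C)C(C)C)ccc1C=O | intermediate
11 | (1S,4E,8S)-5-methoxy-1-[2-methoxy-4-(triisopropylsilyloxy)phenyl]-11-methyl-8-(prop-1-en-2-yl)-1-(trimethylsilyloxy)dodeca-4,10-dien-3-one (formed in the flask) | C=C(C)[C@H](CC=C(C)C)CC/C(OC)=C\C(=O)C[C@H](O[Si](C)(C)C)c1ccc(O[Si](C(C)C)(C(C)C)C(C)C)cc1OC | intermediate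
12 | (2S)-2-[2-methoxy-4-(triisopropylsilyloxy)phenyl]-6-[(3S)-6-methyl-3-(prop-1-en-2-yl)hept-5-en-1-yl]-2,3-dihydro-4H-pyran-4-one | C=C(C)[C@H](CC=C(C)C)CCC1=CC(=O)C[C@@H](c2ccc(O[Si](C(C)C)(C(C)C)C(C)C)cc2OC)O1 | intermediate
13 | (2S)-5-iodo-2-[2-methoxy-4-(triisopropylsilyloxy)phenyl]-6-[(3S)-6-methyl-3-(prop-1-en-2-yl)hept-5-en-1-yl]-2,3-dihydro-4H-pyran-4-one | C=C(C)[C@H](CC=C(C)C)CCC1=C(I)C(=O)C[C@@H](c2ccc(O[Si](C(C)C)(C(C)C)C(C)C)cc2OC)O1 | intermediate
14 | methyl propiolate | C#CC(=O)OC | starting material
15 | methyl (2Z)-3-(tributylstannyl)prop-2-enoate | CCCC[Sn](CCCC)(CCCC)/C=C\C(=O)OC | intermediate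
16 | methyl (2Z)-3-{(2S)-2-[2-methoxy-4-(triisopropylsilyloxy)phenyl]-6-[(3S)-6-methyl-3-(prop-1-en-2-yl)hept-5-en-1-yl]-4-oxo-3,4-dihydro-2H-pyran-5-yl}prop-2-enoate | C=C(C)[C@H](CC=C(C)C)CCC1=C(/C=C\C(=O)OC)C(=O)C[C@@H](c2ccc(O[Si](C(C)C)(C(C)C)C(C)C)cc2OC)O1 | intermediate
17 | (2S)-2-[2-methoxy-4-(triisopropylsilyloxy)phenyl]-8-[(2R)-5-methyl-2-(prop-1-en-2-yl)hex-4-en-1-yl]-2,3-dihydro-4H-chromene-4,7(8H)-dione, both C8 epimers (formed in the flask) | C=C(C)[C@H](CC=C(C)C)CC1C(=O)C=CC2=C1O[C@H](c1ccc(O[Si](C(C)C)(C(C)C)C(C)C)cc1OC)CC2=O | intermediate
18 | 4'-O-triisopropylsilyl alopecurone G, (2S)-7-hydroxy-2-[2-methoxy-4-(triisopropylsilyloxy)phenyl]-8-[(2R)-5-methyl-2-(prop-1-en-2-yl)hex-4-en-1-yl]-2,3-dihydro-4H-chromen-4-one | C=C(C)[C@H](CC=C(C)C)Cc1c(O)ccc2c1O[C@H](c1ccc(O[Si](C(C)C)(C(C)C)C(C)C)cc1OC)CC2=O | intermediate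
19 | alopecurone G, (2S)-7-hydroxy-2-(4-hydroxy-2-methoxyphenyl)-8-[(2R)-5-methyl-2-(prop-1-en-2-yl)hex-4-en-1-yl]-2,3-dihydro-4H-chromen-4-one | C=C(C)[C@H](CC=C(C)C)Cc1c(O)ccc2c1O[C@H](c1ccc(O)cc1OC)CC2=O | target

## Step count and least certain steps

Total step count: 12. Longest linear sequence: 10 steps (steps 1, 2, 3, 4, 5, 7, 8, 10, 11, 12).

**Step 11 (key step, new method).** Most likely to go wrong:

- competing deprotonation at C3, followed by opening of ring C and loss of configuration at C2;
- stalling at the O-acylated stage, or drift of the acrylate to E geometry, if the reverse reactions are slower than expected;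
- slow closure because the acrylate twists out of conjugation on the crowded enol ether.

The fallback uses known chemistry and sets out from 16. The methyl ester is hydrolysed under neutral conditions (Me3SnOH, 1,2-dichloroethane, 70 °C) to the (Z)-acrylic acid F1. F1 is converted with 1-chloro-N,N,2-trimethylprop-1-en-1-amine (CH2Cl2, 0 °C) into the acid chloride F2. Slow addition of F2 to Et3N at high dilution should give, by loss of HCl through C8–H, a dienylketene that closes by thermal six-electron electrocyclisation and tautomerises. This is the established phenol synthesis from unsaturated acid derivatives. It comes back to the route at 18.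

**Step 7.** Most likely to go wrong: slow addition to the electron-rich, ortho-substituted aldehyde; poor or reversed facial selectivity because the ortho-methoxy group can chelate titanium; partial ionisation at the doubly donor-substituted benzylic carbon during the acid-induced cyclisation, with erosion of enantiomeric purity. The fallback sets out from 7 and 10 and replaces catalyst control by reagent control. Ketone 7 is converted into its enol diisopinocampheylborinate (Ipc2BCl, Et3N, Et2O, −78 °C; the antipode that attacks the Si face). Addition to 10 and oxidative work-up give the free aldol, (1S,4E,8S)-1-hydroxy-5-methoxy-1-[2-methoxy-4-(triisopropylsilyloxy)phenyl]-11-methyl-8-(prop-1-en-2-yl)dodeca-4,10-dien-3-one F3. A trace of TFA or pyridinium tosylate cyclises F3 with loss of the methoxy group. It comes back at 12.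

**Step 8.** Most likely to go wrong: competing electrophilic iodination of ring B or iodine-induced reaction at the trisubstituted alkene, and slow substitution at the fully substituted enol ether. The fallback sets out from 7 and moves the iodination to a stage without the arene. I2/pyridine on 7 gives (7S)-3-iodo-4-methoxy-10-methyl-7-(prop-1-en-2-yl)undeca-3,9-dien-2-one F4. LiN(iPr)2/TMSCl converts F4 into the iodo diene {[(7S)-3-iodo-4-methoxy-10-methyl-7-(prop-1-en-2-yl)undeca-1,3,9-trien-2-yl]oxy}(trimethyl)silane F5. F5 is combined with 10 under the conditions of step 7. It comes back at 13.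

**Step 10 (and step 9, which feeds it).** Most likely to go wrong: loss of Z geometry, either in the hydrostannation or by isomerisation during coupling, and protodestannylation. The fallback sets out from 13 and 14 and does without tin. Sonogashira coupling (PdCl2(PPh3)2, CuI, iPr2NEt, THF, 0 °C) gives the alkynoate methyl 3-{(2S)-2-[2-methoxy-4-(triisopropylsilyloxy)phenyl]-6-[(3S)-6-methyl-3-(prop-1-en-2-yl)hept-5-en-1-yl]-4-oxo-3,4-dihydro-2H-pyran-5-yl}prop-2-ynoate F6. Semi-hydrogenation of F6 (H2, Pd/CaCO3 poisoned with Pb(OAc)2, quinoline, EtOAc) gives the cis-alkene by construction. It comes back at 16.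

**Step 3.** Most likely to go wrong: enolisation toward the methylene (leading to an allene or internal alkyne), incomplete elimination, and consumption of the acylating amide by residual base. The fallback sets out from 3 and gives up the alkyne. Claisen condensation with ethyl acetate (NaH, THF), which acylates the methyl group, gives (7S)-10-methyl-7-(prop-1-en-2-yl)undec-9-ene-2,4-dione F7. TMSCl/Et3N and then LiN(iPr)2/TMSCl convert F7 into the bis-silyl dienol ether (7S)-10-methyl-7-(prop-1-en-2-yl)-2,4-bis(trimethylsilyloxy)undeca-1,3,9-triene F8. An internal regioisomer is expected alongside F8; it does not lead to 12 and is removed after cyclisation. F8 is combined with 10 under the conditions of step 7. It comes back at 12.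

## Further compounds

F1 | step 11 | (2Z)-3-{(2S)-2-[2-methoxy-4-(triisopropylsilyloxy)phenyl]-6-[(3S)-6-methyl-3-(prop-1-en-2-yl)hept-5-en-1-yl]-4-oxo-3,4-dihydro-2H-pyran-5-yl}prop-2-enoic acid | C=C(C)[C@H](CC=C(C)C)CCC1=C(/C=C\C(=O)O)C(=O)C[C@@H](c2ccc(O[Si](C(C)C)(C(C)C)C(C)C)cc2OC)O1
F2 | step 11 | (2Z)-3-{(2S)-2-[2-methoxy-4-(triisopropylsilyloxy)phenyl]-6-[(3S)-6-methyl-3-(prop-1-en-2-yl)hept-5-en-1-yl]-4-oxo-3,4-dihydro-2H-pyran-5-yl}prop-2-enoyl chloride | C=C(C)[C@H](CC=C(C)C)CCC1=C(/C=C\C(=O)Cl)C(=O)C[C@@H](c2ccc(O[Si](C(C)C)(C(C)C)C(C)C)cc2OC)O1
F3 | step 7 | (1S,4E,8S)-1-hydroxy-5-methoxy-1-[2-methoxy-4-(triisopropylsilyloxy)phenyl]-11-methyl-8-(prop-1-en-2-yl)dodeca-4,10-dien-3-one | C=C(C)[C@H](CC=C(C)C)CC/C(OC)=C\C(=O)C[C@H](O)c1ccc(O[Si](C(C)C)(C(C)C)C(C)C)cc1OC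
F4 | step 8 | (7S)-3-iodo-4-methoxy-10-methyl-7-(prop-1-en-2-yl)undeca-3,9-dien-2-one | C=C(C)[C@H](CC=C(C)C)CCC(OC)=C(I)C(C)=O
F5 | step 8 | {[(7S)-3-iodo-4-methoxy-10-methyl-7-(prop-1-en-2-yl)undeca-1,3,9-trien-2-yl]oxy}(trimethyl)silane | C=C(C)[C@H](CC=C(C)C)CCC(OC)=C(I)C(=C)O[Si](C)(C)C
F6 | step 10 | methyl 3-{(2S)-2-[2-methoxy-4-(triisopropylsilyloxy)phenyl]-6-[(3S)-6-methyl-3-(prop-1-en-2-yl)hept-5-en-1-yl]-4-oxo-3,4-dihydro-2H-pyran-5-yl}prop-2-ynoate | C=C(C)[C@H](CC=C(C)C)CCC1=C(C#CC(=O)OC)C(=O)C[C@@H](c2ccc(O[Si](C(C)C)(C(C)C)C(C)C)cc2OC)O1
F7 | step 3 | (7S)-10-methyl-7-(prop-1-en-2-yl)undec-9-ene-2,4-dione | C=C(C)[C@H](CC=C(C)C)CCC(=O)CC(C)=O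
F8 | step 3 | (7S)-10-methyl-7-(prop-1-en-2-yl)-2,4-bis(trimethylsilyloxy)undeca-1,3,9-triene | C=C(C)[C@H](CC=C(C)C)CCC(O[Si](C)(C)C)=CC(=C)O[Si](C)(C)C
A1 | alternative 1 | 6-(dimethoxymethyl)-2-[(2R)-5-methyl-2-(prop-1-en-2-yl)hex-4-en-1-yl]-3-(triisopropylsilyloxy)phenol | C=C(C)[C@H](CC=C(C)C)Cc1c(O[Si](C(C)C)(C(C)C)C(C)C)ccc(C(OC)OC)c1O
A2 | alternative 1 | (3E)-1-diazo-5,5-dimethoxypent-3-en-2-one | COC(OC)/C=C/C(=O)C=[N+]=[N-]
A3 | alternative 1 | triisopropyl{[(4R)-7-methyl-4-(prop-1-en-2-yl)oct-6-en-1-yn-1-yl]oxy}silane | C=C(C)[C@H](CC=C(C)C)CC#CO[Si](C(C)C)(C(C)C)C(C)C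
A4 | alternative 2 | (2S)-7-(methoxymethoxy)-2-[2-methoxy-4-(methoxymethoxy)phenyl]-8-[(2R)-5-methyl-2-(prop-1-en-2-yl)hex-4-en-1-yl]-4-(triethylsilyloxy)chromane, both C4 epimers | C=C(C)[C@H](CC=C(C)C)Cc1c(OCOC)ccc2c1O[C@H](c1ccc(OCOC)cc1OC)CC2O[Si](CC)(CC)CC
A5 | alternative 2 | 6-{(3S)-3-hydroxy-3-[2-methoxy-4-(methoxymethoxy)phenyl]-1-(triethylsilyloxy)propyl}-3-(methoxymethoxy)-2-[(2R)-5-methyl-2-(prop-1-en-2-yl)hex-4-en-1-yl]phenyl trifluoromethanesulfonate, both epimers at the silyloxy carbon | C=C(C)[C@H](CC=C(C)C)Cc1c(OCOC)ccc(C(O[Si](CC)(CC)CC)C[C@H](O)c2ccc(OCOC)cc2OC)c1OS(=O)(=O)C(F)(F)F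
A6 | alternative 3 | (3R)-3-[4-(tert-butyldimethylsilyloxy)-2-methoxyphenyl]-1-{4-(tert-butyldimethylsilyloxy)-2-hydroxy-3-[(2R)-5-methyl-2-(prop-1-en-2-yl)hex-4-en-1-yl]phenyl}-3-(triethylsilyloxy)propan-1-one | C=C(C)[C@H](CC=C(C)C)Cc1c(O[Si](C)(C)C(C)(C)C)ccc(C(=O)C[C@@H](O[Si](CC)(CC)CC)c2ccc(O[Si](C)(C)C(C)(C)C)cc2OC)c1O
A7 | alternative 3 | 3-(tert-butyldimethylsilyloxy)-1-methoxy-2-[(2R)-5-methyl-2-(prop-1-en-2-yl)hex-4-en-1-yl]-1-(trimethylsilyloxy)buta-1,3-diene | C=C(C)[C@H](CC=C(C)C)CC(C(=C)O[Si](C)(C)C(C)(C)C)=C(OC)O[Si](C)(C)C
A8 | alternative 3 | (5R)-5-[4-(tert-butyldimethylsilyloxy)-2-methoxyphenyl]-5-(triethylsilyloxy)pent-1-yn-3-one | C#CC(=O)C[C@@H](O[Si](CC)(CC)CC)c1ccc(O[Si](C)(C)C(C)(C)C)cc1OC
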